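The ratio of left-handed product to the left-handed share of the charge stood at 1.28 in the blue flask after 30.0 h, so left-handed substrate is being resupplied by crossing over from right-handed substrate (the racemisation of a dynamic kinetic resolution), and the open question is which step the flask is waiting for at 40 h. The proposed steps are coupling of each substrate with coupling partner on the catalyst, crossing between the substrates, and catalyst going over to dormant form.

the same everywhere: left-handed substrate 0.30 M; right-handed substrate 0.30 M; catalyst 1.5 mM
- blue: coupling partner 0.66 M; temperature 80 °C; the very flask that is asked about, followed so far
- ochre: coupling partner 0.33 M; temperature 86 °C; run made earlier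
- flask: coupling partner 0.660 M; temperature 80 °C; time 40 h

| run | time / h | left-handed product / % | left-handed substrate / % |
|---|---|---|---|
| blue | 8.00 | 52.1 | 3.5 |
| blue | 15.0 | 58.2 | 2.8 |
| blue | 25.0 | 62.4 | 3.3 |
| blue | 30.0 | 64.2 | 3.1 |
| ochre | 1.33 | 21.8 | 29.4 |
| ochre | 3.00 | 30.7 | 21.7 |
| ochre | 4.00 | 34.4 | 19.4 |
| ochre | 6.00 | 38.1 | 17.4 |

(scatter of a reading: 0.3 percentage points)

- catalyst is single-handed; left-handed substrate and right-handed substrate are mirror images of each other, charged as a racemate, each of them at the stated concentration
- left-handed product taken out counts as made
- steps that have been proposed: coupling partner + catalyst + left-handed substrate -> catalyst + left-handed product; coupling partner + catalyst + right-handed substrate -> catalyst + right-handed product; left-handed substrate <-> right-handed substrate; catalyst <-> dormant form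
- additions bring no volume worth counting

- Sunday's: at 40 h take out 90% of the left-handed product then present, then wait 3.0 d
- Saturday's: at 40 h add coupling partner, 50.0% of the amount charged, then wait 3.0 d
- Tuesday's: at 40 h add catalyst, 100% of the amount charged, then wait 3.0 d
- Monday's: change nothing and wait 3.0 d more
- Wednesday's: at 40 h raise the temperature by 15 K, then wait 3.0 d

* left-handed product, in percent of the left-handed substrate and right-handed substrate together first charged, at 40 h
* what to do for the largest gain in left-handed product; "none" if nothing gains more than 2 percentage points (Sunday's / Saturday's / Tuesday's / Monday's / Wednesday's / none)
* left-handed product present, with what was taken out counted in, in percent of the left-handed substrate and right-handed substrate together first charged, after Sunday's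
* left-handed product present, with what was taken out counted in, in percent of the left-handed substrate and right-handed substrate together first charged, after Tuesday's

Over the last two blue readings I get 6.16 h, and this is the capture half-life: ln(2) times the left-handed substrate standing, divided by the rate at which left-handed product rises. It is a reading, carrying the scatter of 0.3 percentage points on each value. While left-handed substrate holds level, crossing supplies what capture takes, so right-handed over left-handed substrate equals one plus the crossing half-life divided by the capture half-life.

Two of us read this differently. The first holds the coupling view: left-handed product still climbed from 62.4% to 64.2% late in the blue flask, so coupling is what is slow, and Tuesday's, which adds 100% of the catalyst charged, should win by shortening the capture half-life. The second holds the crossing view: at that reading 30.0 h holds 4.87 capture half-lives, yet left-handed substrate in the blue flask stayed near 3.1% from 8.00 h onward, so what stands there is freshly crossed material. Added catalyst can at once capture no more than that 3.1%, and after it the flow is whatever crossing delivers. Since 3.0 d holds 11.7 capture half-lives, waiting already gives capture time, and I side with the second: the step to speed is crossing.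

The forecast, made by its own reckoning and not by mine, takes the second side: 67% at 40 h, 77% after Sunday's, 78% after Tuesday's, and Wednesday's as best, on the ground that, in its words, “Heat favours racemisation and completes conversion”.

The simulation gives 67.4%, 77.5% and 78.1%, with Wednesday's best at a gain of 15 points against 11 points for Tuesday's and 10 points for Monday's, so the forecast held and Tuesday's, the first view's choice, is not the best.

    coupling partner + catalyst + left-handed substrate → catalyst + left-handed product (k = 15.4 M⁻² min⁻¹, Ea = 42.0 kJ mol⁻¹)
    coupling partner + catalyst + right-handed substrate → catalyst + right-handed product (k = 0.909 M⁻² min⁻¹, Ea = 39.0 kJ mol⁻¹)
    left-handed substrate ⇌ right-handed substrate (k = 4.11 × 10⁻⁴ min⁻¹, Ea = 114 kJ mol⁻¹)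
    catalyst ⇌ dormant form (K = 1.90, k = 7.90 × 10⁻⁴ min⁻¹, Ea = 129 kJ mol⁻¹, ΔH = −61.0 kJ mol⁻¹)
    (constants at 80 °C)

In the asked flask at 40.0 h capture uses left-handed substrate 3.4 times as fast as forward crossing does, the capture half-life of 6.16 h read from the last two blue readings standing against a forward crossing half-life of 28 h, and right-handed substrate at 13.6% stands over left-handed substrate at 3.19% by a factor of 4.26. The coupling view has its region in the ochre flask, where the same reckoning on the last two readings gives 6.89 h, longer than the 6.00 h run, left-handed substrate still reads 17.4%, and raising coupling partner to the asked flask's charge lifts left-handed product there from 38.1% to 52.9%.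

The runs are calculated with made-up constants.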